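Ring C is disconnected across C3–C4. C4 is drawn as the carbon of a silyl enol ether attached to C4a of ring A, and C3 as the inner carbon of a vinyl group on the ether carbon C2. Ring-closing metathesis of these two alkenes closes the pyran ring in one operation and leaves C4 as an enol silane, ready for trans-selective oxygenation at C3. The precursor is the (S)-1-arylallyl ether of a 2-hydroxyacetophenone (ring A: C8 prenyl, two MOM ethers) whose ketone is masked as its TBS enol ether. C2 is set earlier by iridium-catalysed allylic etherification, and ring B arrives with its prenyl group and MOM ether in place.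

Key step: step 10

Remark: the (Sa,S,S) phosphoramidite is assumed to give the (S)-configured branched ether, the usual sense for aryl-substituted allyl carbonates; if a first run shows the opposite sense, the mirror-image ligand is used.

Abbreviations: prenyl = 3-methylbut-2-en-1-yl; MOM = methoxymethyl; TBS = tert-butyldimethylsilyl.

Step 1
Reactants: 1 2,4,6-trihydroxyacetophenone; 2 prenyl bromide
Product: 3 2,4,6-trihydroxy-3-prenylacetophenone
Conditions: DBU (1.0 equiv), 2 (0.8 equiv), THF, 0 °C → rt
Reagents that add atoms: none
Why: Base-mediated nuclear C-prenylation (C-alkylation of an ambident phloroglucinol phenoxide) is a known reaction of this acetophenone, and because ring positions 3 and 5 are equivalent only over-alkylation has to be held back by keeping the bromide limiting.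

Step 2
Reactants: 3 2,4,6-trihydroxy-3-prenylacetophenone
Product: 4 2-hydroxy-4,6-bis(methoxymethoxy)-3-prenylacetophenone
Conditions: MOMCl (2.2 equiv), i-Pr2NEt, CH2Cl2, 0 °C
Reagents that add atoms: chloromethyl methyl ether, COCCl
Why: Williamson-type O-alkylation takes the unchelated, most acidic 4-OH first and then the less hindered 6-OH, whereas the 2-OH, wedged between the acetyl and prenyl groups and held in the hydrogen bond to the carbonyl, should remain free, which is the differentiation that later places the prenyl group at C8.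

Step 3
Reactants: 5 4-hydroxybenzaldehyde; 2 prenyl bromide
Product: 6 4-hydroxy-3-prenylbenzaldehyde
Conditions: KOH (10 % aq.), rt
Reagents that add atoms: none
Why: Ortho C-alkylation of a phenoxide in water, where hydrogen bonding shields the oxygen, is a known direct route to this aldehyde; the para position is blocked and the two ortho positions are equivalent.

Step 4
Reactants: 6 4-hydroxy-3-prenylbenzaldehyde
Product: 7 4-(methoxymethoxy)-3-prenylbenzaldehyde
Conditions: MOMCl, i-Pr2NEt, CH2Cl2, 0 °C → rt
Reagents that add atoms: chloromethyl methyl ether, COCCl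
Why: Williamson-type O-alkylation of the only hydroxyl gives a MOM ether that is stable to the ylide, hydride, aryloxide and ruthenium steps that follow and is removed together with the ring A acetals at the end.

Step 5
Reactants: 7 4-(methoxymethoxy)-3-prenylbenzaldehyde
Product: 8 ethyl (E)-3-[4-(methoxymethoxy)-3-prenylphenyl]prop-2-enoate
Conditions: Ph3P=CHCO2Et, toluene, 80 °C
Reagents that add atoms: ethyl (triphenylphosphoranylidene)acetate, CCOC(=O)C=P(c1ccccc1)(c1ccccc1)c1ccccc1
Why: Wittig olefination with a stabilised ylide should give the E-cinnamate needed for a linear allylic carbonate.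

Step 6
Reactants: 8 ethyl (E)-3-[4-(methoxymethoxy)-3-prenylphenyl]prop-2-enoate
Product: 9 (E)-3-[4-(methoxymethoxy)-3-prenylphenyl]prop-2-en-1-ol
Conditions: i-Bu2AlH (2.2 equiv), CH2Cl2, −78 °C
Reagents that add atoms: none
Why: 1,2-Reduction of the conjugated ester with i-Bu2AlH at low temperature should give the allylic alcohol without touching the alkenes or the acetal.

Step 7
Reactants: 9 (E)-3-[4-(methoxymethoxy)-3-prenylphenyl]prop-2-en-1-ol
Product: 10 methyl (E)-3-[4-(methoxymethoxy)-3-prenylphenyl]prop-2-en-1-yl carbonate
Conditions: ClCO2Me, pyridine, CH2Cl2, 0 °C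
Reagents that add atoms: methyl chloroformate, COC(=O)Cl
Why: O-Acylation of the primary allylic alcohol with a chloroformate gives the carbonate leaving group used in iridium-catalysed allylic substitution.

Step 8
Reactants: 4 2-hydroxy-4,6-bis(methoxymethoxy)-3-prenylacetophenone; 10 methyl (E)-3-[4-(methoxymethoxy)-3-prenylphenyl]prop-2-en-1-yl carbonate
Product: 12 1-{2-[(1S)-1-[4-(methoxymethoxy)-3-prenylphenyl]prop-2-en-1-yl]oxy-4,6-bis(methoxymethoxy)-3-prenylphenyl}ethanone, via sodium 2-acetyl-3,5-bis(methoxymethoxy)-6-prenylphenolate 11 (not isolated)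
Conditions: 4 (1.2 equiv), NaH, THF, 0 °C; then 10, [Ir(cod)Cl]2 (2 mol %), (Sa,S,S)-O,O'-(1,1'-binaphthyl-2,2'-diyl)-N,N-bis(1-phenylethyl)phosphoramidite (4 mol %, pre-activated with n-PrNH2), THF, 40 °C
Reagents that add atoms: none
Why: Iridium-catalysed asymmetric allylic etherification: the cyclometalated iridium phosphoramidite complex ionises the linear carbonate and the aryloxide attacks the aryl-substituted terminus of the allyl complex anti to the metal, so that the branched ether forms and the ligand fixes the new stereocentre as S (the later C2); ortho-substituted aryloxides are established partners and the ketone, tied up as a chelated acylphenoxide, is left alone.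

Step 9
Reactants: 12 1-{2-[(1S)-1-[4-(methoxymethoxy)-3-prenylphenyl]prop-2-en-1-yl]oxy-4,6-bis(methoxymethoxy)-3-prenylphenyl}ethanone
Product: 13 TBS enol ether of 12, tert-butyl{[1-(2-{[(1S)-1-[4-(methoxymethoxy)-3-prenylphenyl]prop-2-en-1-yl]oxy}-4,6-bis(methoxymethoxy)-3-prenylphenyl)ethenyl]oxy}dimethylsilane
Conditions: TBSOTf (1.3 equiv), Et3N (3 equiv), CH2Cl2, −78 → 0 °C
Reagents that add atoms: tert-butyldimethylsilyl trifluoromethanesulfonate, CC(C)(C)[Si](C)(C)OS(=O)(=O)C(F)(F)F
Why: Soft enolisation of the aryl methyl ketone (silyl triflate and amine) gives the only possible enol silane, and the excess amine keeps the medium basic so that the MOM acetals and the benzylic allylic ether survive.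

Step 10
Reactants: 13 TBS enol ether of 12
Product: 14 (2S)-4-(tert-butyldimethylsilyloxy)-5,7-bis(methoxymethoxy)-2-[4-(methoxymethoxy)-3-prenylphenyl]-8-prenyl-2H-chromene
Conditions: second-generation Grubbs catalyst (H2IMes)(PCy3)Cl2Ru=CHPh (10 mol %), 1,4-benzoquinone (20 mol %), toluene (0.005 M), 60 °C, Ar sparge
Reagents that add atoms: none
Why: The ruthenium benzylidene first exchanges onto the monosubstituted vinyl group at C2, the new alkylidene adds across the 1,1-disubstituted enol ether on C4a with ruthenium on the CH2 terminus, and cycloreversion of the ruthenacyclobutane forms C3=C4 and releases Ru=CH2, which carries the chain with loss of ethene. The closest known reaction type is ring-closing metathesis of silyl enol ethers with allyl groups to cyclic enol silanes (for example 4-silyloxy-1,2-dihydroquinolines), together with the allyl aryl ether/styrene closure to 2H-chromenes. Ring C closes as a six-membered ring with the new double bond endocyclic; no stereocentre is formed, and C2, which is never part of a metallacycle and meets neither base nor acid, keeps its configuration (the quinone traps ruthenium hydrides that could shift the allylic double bond). The selectivity needed is six-membered closure onto the enol ether in preference to seven-membered closure onto the C8 prenyl group and to intermolecular events at either prenyl group. The substrate secures it because the enol ether is a 1,1-disubstituted alkene with a free CH2 terminus whereas the prenyl alkenes are trisubstituted and would release the sluggish Ru=CMe2 carbene, because six-membered closure is kinetically preferred over seven-membered, and because high dilution suppresses cross-metathesis.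

Step 11
Reactants: 14 (2S)-4-(tert-butyldimethylsilyloxy)-5,7-bis(methoxymethoxy)-2-[4-(methoxymethoxy)-3-prenylphenyl]-8-prenyl-2H-chromene
Product: 16 (2R,3R)-3-(tert-butyldimethylsilyloxy)-5,7-bis(methoxymethoxy)-2-[4-(methoxymethoxy)-3-prenylphenyl]-8-prenylchroman-4-one, via 3,4-epoxy-4-silyloxyflavan 15 (not isolated)
Conditions: trans-2-(phenylsulfonyl)-3-phenyloxaziridine (1.2 equiv), CHCl3, rt → 50 °C
Reagents that add atoms: 2-(phenylsulfonyl)-3-phenyloxaziridine, O=S(=O)(c1ccccc1)N1OC1c1ccccc1
Why: Rubottom-type oxidation: the N-sulfonyloxaziridine transfers oxygen to the electron-rich enol silane on the face of ring C opposite to the C2 aryl group and the silyloxy epoxide opens with 1,4-silyl shift to the 2,3-trans α-silyloxy ketone, so C3 is set as R by substrate control, while the reagent is too weak an epoxidising agent to attack the trisubstituted prenyl alkenes at this temperature.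

Step 12
Reactants: 16 (2R,3R)-3-(tert-butyldimethylsilyloxy)-5,7-bis(methoxymethoxy)-2-[4-(methoxymethoxy)-3-prenylphenyl]-8-prenylchroman-4-one
Product: 17 Lespedezaflavanone C
Conditions: HCl (3 M aq.)/MeOH 1:10, 40 °C
Reagents that add atoms: none
Why: Acid-catalysed acetal solvolysis removes the three MOM groups and the same medium methanolyses the secondary silyl ether (any 3-hydroxy material from step 11 converges here), while short exposure to dilute acid at 40 °C should leave the prenyl groups uncyclised and, with no base present, C2 and C3 untouched.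

Compound list
1 | 2,4,6-trihydroxyacetophenone | CC(=O)c1c(O)cc(O)cc1O | starting material
2 | prenyl bromide (1-bromo-3-methylbut-2-ene) | CC(C)=CCBr | starting material
3 | 2,4,6-trihydroxy-3-prenylacetophenone | CC(=O)c1c(O)cc(O)c(CC=C(C)C)c1O | intermediate
4 | 2-hydroxy-4,6-bis(methoxymethoxy)-3-prenylacetophenone | CC(=O)c1c(OCOC)cc(OCOC)c(CC=C(C)C)c1O | intermediate
5 | 4-hydroxybenzaldehyde | O=Cc1ccc(O)cc1 | starting material
6 | 4-hydroxy-3-prenylbenzaldehyde | O=Cc1ccc(O)c(CC=C(C)C)c1 | intermediate
7 | 4-(methoxymethoxy)-3-prenylbenzaldehyde | O=Cc1ccc(OCOC)c(CC=C(C)C)c1 | intermediate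
8 | ethyl (E)-3-[4-(methoxymethoxy)-3-prenylphenyl]prop-2-enoate | CCOC(=O)/C=C/c1ccc(OCOC)c(CC=C(C)C)c1 | intermediate
9 | (E)-3-[4-(methoxymethoxy)-3-prenylphenyl]prop-2-en-1-ol | OC/C=C/c1ccc(OCOC)c(CC=C(C)C)c1 | intermediate
10 | methyl (E)-3-[4-(methoxymethoxy)-3-prenylphenyl]prop-2-en-1-yl carbonate | COC(=O)OC/C=C/c1ccc(OCOC)c(CC=C(C)C)c1 | intermediate
11 | sodium 2-acetyl-3,5-bis(methoxymethoxy)-6-prenylphenolate | CC(=O)c1c(OCOC)cc(OCOC)c(CC=C(C)C)c1[O-].[Na+] | intermediate
12 | 1-{2-[(1S)-1-[4-(methoxymethoxy)-3-prenylphenyl]prop-2-en-1-yl]oxy-4,6-bis(methoxymethoxy)-3-prenylphenyl}ethanone | C=C[C@H](Oc1c(CC=C(C)C)c(OCOC)cc(OCOC)c1C(C)=O)c1ccc(OCOC)c(CC=C(C)C)c1 | intermediate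
13 | TBS enol ether of 12 (1-silyloxyvinyl group on C4a, S at the allylic ether carbon) | C=C[C@H](Oc1c(CC=C(C)C)c(OCOC)cc(OCOC)c1C(=C)O[Si](C)(C)C(C)(C)C)c1ccc(OCOC)c(CC=C(C)C)c1 | intermediate
14 | (2S)-4-(tert-butyldimethylsilyloxy)-5,7-bis(methoxymethoxy)-2-[4-(methoxymethoxy)-3-prenylphenyl]-8-prenyl-2H-chromene | CC(C)=CCc1cc([C@H]2Oc3c(CC=C(C)C)c(OCOC)cc(OCOC)c3C(O[Si](C)(C)C(C)(C)C)=C2)ccc1OCOC | intermediate
15 | 3,4-epoxide of 14 with the oxirane oxygen trans to the C2 aryl group (flavan numbering 2R,3R,4R), silyloxy group on C4 | CC(C)=CCc1cc([C@H]2Oc3c(CC=C(C)C)c(OCOC)cc(OCOC)c3[C@]4(O[Si](C)(C)C(C)(C)C)O[C@H]24)ccc1OCOC | intermediate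
16 | (2R,3R)-3-(tert-butyldimethylsilyloxy)-5,7-bis(methoxymethoxy)-2-[4-(methoxymethoxy)-3-prenylphenyl]-8-prenylchroman-4-one | CC(C)=CCc1cc([C@H]2Oc3c(CC=C(C)C)c(OCOC)cc(OCOC)c3C(=O)[C@@H]2O[Si](C)(C)C(C)(C)C)ccc1OCOC | intermediate
17 | Lespedezaflavanone C, (2R,3R)-3,5,7-trihydroxy-2-(4-hydroxy-3-prenylphenyl)-8-prenylchroman-4-one | CC(C)=CCc1cc([C@H]2Oc3c(CC=C(C)C)c(O)cc(O)c3C(=O)[C@@H]2O)ccc1O | target

Total step count: 12. Longest linear sequence: 10 steps (steps 3 to 7, then 8 to 12).

Steps most likely to fail

Step 10. The ruthenium alkylidene formed at the C2 vinyl group may close the seven-membered ring onto the C8 prenyl group with loss of isobutene. It may also stall at the hindered, electron-rich enol ether, or ruthenium hydrides may move the allylic double bond and destroy C2. The fallback sets out from 4 and 7 and comes back at 14. It closes ring C through the O1–C2 bond and sets C2 by resolution. Claisen–Schmidt condensation of 4 with 7 (KOH, EtOH, rt) should give the 2'-hydroxychalcone F1. Oxa-Michael cyclisation through its only free phenol (NaOAc, EtOH, reflux) should give the racemic 8-prenylflavanone F2. Kinetic resolution by asymmetric transfer hydrogenation (RuCl(p-cymene)(TsDPEN), HCO2H/Et3N, with the catalyst enantiomer chosen to reduce the 2R ketone) should leave the (2S)-flavanone F3, while the 2R enantiomer is reduced to the separable cis-flavan-4-ol F4. Silylation of F3 (TBSOTf, Et3N, CH2Cl2, −78 → 0 °C) then gives 14. At most half of the material is carried on.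

Step 8. The chelated, doubly ortho-substituted acylphenoxide may attack the allyliridium complex slowly. Because it is also a good leaving group, the branched ether may re-ionise on the metal, which erodes the branched-to-linear ratio and the enantiomeric purity. The fallback sets out from 7 and 4 and comes back at 12. Enantioselective addition of Zn(CH=CH2)2 to aldehyde 7, catalysed by a chiral β-amino alcohol, should give the (R)-allylic alcohol F5. Mitsunobu etherification of F5 with phenol 4 (PPh3, diisopropyl azodicarboxylate, toluene, −20 °C) should then give 12 with inversion at the carbinol carbon. The low temperature and non-polar solvent are meant to hold back ionisation and allylic transposition.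

Step 11. Oxygen transfer to the hindered, aryl-conjugated enol silane may be slow, so that protodesilylation to the unoxidised flavanone competes. Attack on the two faces of ring C may also be incompletely differentiated. The fallback sets out from 14 and comes back at 17. Acetoxylation of the enol silane with Pb(OAc)4 (CH2Cl2, −20 °C), a known alternative to peroxide-type oxidants that gives 2,3-trans-3-acetoxyflavanones, should give the (2R,3R)-3-acetoxy ketone F6. Acid methanolysis (HCl, MeOH, 40 °C) then removes the acetate and the three MOM groups to give 17.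

Further compounds
F1 | step 10 | (E)-1-[2-hydroxy-4,6-bis(methoxymethoxy)-3-prenylphenyl]-3-[4-(methoxymethoxy)-3-prenylphenyl]prop-2-en-1-one | COCOc1cc(OCOC)c(CC=C(C)C)c(O)c1C(=O)/C=C/c1ccc(OCOC)c(CC=C(C)C)c1
F2 | step 10 | racemic 5,7-bis(methoxymethoxy)-2-[4-(methoxymethoxy)-3-prenylphenyl]-8-prenylchroman-4-one | CC(C)=CCc1cc(C2CC(=O)c3c(OCOC)cc(OCOC)c(CC=C(C)C)c3O2)ccc1OCOC
F3 | step 10 | (2S)-5,7-bis(methoxymethoxy)-2-[4-(methoxymethoxy)-3-prenylphenyl]-8-prenylchroman-4-one | CC(C)=CCc1cc([C@H]2Oc3c(CC=C(C)C)c(OCOC)cc(OCOC)c3C(=O)C2)ccc1OCOC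
F4 | step 10 | (2R,4R)-5,7-bis(methoxymethoxy)-2-[4-(methoxymethoxy)-3-prenylphenyl]-8-prenylchroman-4-ol (2,4-cis) | CC(C)=CCc1cc([C@@H]2Oc3c(CC=C(C)C)c(OCOC)cc(OCOC)c3[C@H](O)C2)ccc1OCOC
F5 | step 8 | (1R)-1-[4-(methoxymethoxy)-3-prenylphenyl]prop-2-en-1-ol | C=C[C@@H](O)c1ccc(OCOC)c(CC=C(C)C)c1
F6 | step 11 | (2R,3R)-3-acetoxy-5,7-bis(methoxymethoxy)-2-[4-(methoxymethoxy)-3-prenylphenyl]-8-prenylchroman-4-one | CC(C)=CCc1cc([C@H]2Oc3c(CC=C(C)C)c(OCOC)cc(OCOC)c3C(=O)[C@@H]2OC(C)=O)ccc1OCOC
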